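- The constants I can read before the new flasks are few: a final level and a starting slope from each earlier run, each reading carrying a scatter of 0.5 percentage points.

| flask | substrate | partner | protic impurity | free catalyst | temperature | remark | time |
|---|---|---|---|---|---|---|---|
| Thursday's | 0.32 M | 0.304 M (fed, over 8.0 s) | 0.032 M | 3 mM | −15 °C | run made earlier; the fed solution adds 0.25 times the starting volume |  |
| Sunday's | 0.32 M | 0.304 M (fed, over 8.0 s) | 0.032 M | 4.7 mM | 2 °C | run made earlier; the fed solution adds 0.25 times the starting volume |  |
| red | 0.32 M | 0.304 M (fed, over 8.0 s) | 0.0320 M | 3.2 mM |  | at −10 °C until 8.0 s, from then on at 15 °C; the fed solution adds 0.25 times the starting volume | 10 min |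
| teal | 0.32 M | 0.304 M (fed, over 8.0 s) | 0.0320 M | 2.0 mM |  | at 15 °C throughout; the fed solution adds 0.25 times the starting volume | 10 min |

| run | time / min | target / % |
|---|---|---|
| Thursday's | 0.833 | 18.2 |
| Thursday's | 2.50 | 52.3 |
| Thursday's | 5.00 | 77.6 |
| Thursday's | 8.00 | 83.9 |
| Thursday's | 10.0 | 84.8 |
| Sunday's | 0.500 | 51.8 |
| Sunday's | 1.33 | 82.4 |
| Sunday's | 3.00 | 84.8 |
| Sunday's | 4.00 | 84.6 |
| Sunday's | 6.00 | 84.7 |

(readings scatter by 0.5 percentage points)

- charges are per starting volume, the dose included; the dosed solution carries all of it

- which one finishes higher in amount of target, in percent of the substrate charged ("neither" within 2 percentage points) (red / teal / neither)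
- amount of target at the end, in percent of the substrate charged, red
- amount of target at the end, in percent of the substrate charged, teal

- The level comes first. Thursday's run ends at 84.8 % and Sunday's stands at 84.8 %, although their temperatures and catalyst charges differ.
- I take the reaction of partner with protic impurity as settled, one for one, and reckon with what it leaves free. That gives 85.0 %, the usable-partner ceiling: the partner charge less the impurity charge, over the substrate charge.
- Partner is the limiting reagent here, because the 0.272 M left free is less than the 0.32 M of substrate. Red and teal have the same three charges, so they share this ceiling.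
- Now the slope. The chord to the first reading gives 0.218 min⁻¹ of the substrate charged for Thursday's run and 1.04 min⁻¹ for Sunday's.
- Per unit of catalyst, Sunday's slope is 3.03 times Thursday's, which I read as an activation energy near 38.5 kJ mol⁻¹.
- Carried to 15 °C, that reading gives teal a starting slope of 0.941 min⁻¹ and red, once it is warm, a slope of 1.51 min⁻¹. Red's cold stretch of 8.0 s is much shorter than the 10 min of the run.
- The knee is where a straight line at that slope would meet the ceiling: 0.903 min for teal and 0.563 min for red.
- The tail takes longer. Sunday's run is level by 3.00 min, which is 3.67 times its own knee, and the same factor puts teal's level near 3.32 min and red's near 2.07 min. Both come before 10 min.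
- The forecast says neither, with 85 % for red and 85 % for teal, on the ground that “the impurity destroys one partner each, quickly and completely”. My ceiling stands at the same level, and I commit to the same answer.

    partner + free catalyst ⇌ catalyst intermediate A (K = 2.40 M⁻¹, k = 29.0 M⁻¹ s⁻¹, Ea = 36.0 kJ mol⁻¹, ΔH = −20.0 kJ mol⁻¹)
    catalyst intermediate A → by-product + catalyst intermediate B (k = 4.40 s⁻¹, Ea = 50.0 kJ mol⁻¹)
    catalyst intermediate B → catalyst intermediate C (k = 4.70 s⁻¹, Ea = 63.0 kJ mol⁻¹)
    substrate + catalyst intermediate C → catalyst intermediate D (k = 780 M⁻¹ s⁻¹, Ea = 37.0 kJ mol⁻¹)
    catalyst intermediate D → free catalyst + target (k = 2.40 s⁻¹, Ea = 61.0 kJ mol⁻¹)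
    partner → decomposition product (k = 3.40 × 10⁻⁵ s⁻¹, Ea = 77.0 kJ mol⁻¹)
    partner + protic impurity → quenched reagent (k = 1.40 M⁻¹ s⁻¹, Ea = 50.0 kJ mol⁻¹)
    (constants at −10 °C)

- The flasks give 83.9 % for red and 83.3 % for teal, so the answer is neither, with 0.60 points between them. At 10.0 min teal holds 0.00435 M of decomposition product and red 0.00270 M, in the volume swollen by the feed. Taking that partner off the ceiling leaves 83.3 % for teal and 83.9 % for red. The answer would change with the partner charge: the neighbour of teal with a quarter of it, 0.076 M, has a ceiling of 13.7 % and gives 13.5 %.

The readings are calculated with constants of no real substance; the scatter is artificial.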